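**Strategy.** The dihydrofuran ring is cut at O1–C2 and C3a–C3: the ortho pair O1/C3a of the benzene ring acts as a 1,3-dinucleophile, C3/C2 as a 1,2-dielectrophile. The trilithio species from 4,6-dibromoresorcinol adds to (R)-3,3-dimethyloxirane-2-carbaldehyde (C3a–C3, Felkin–Anh), and the neighbouring phenoxide then opens the epoxide 5-exo with inversion (O1–C2), giving the cis-2,3-disubstituted dihydrobenzofuran in one operation. The symmetry of the resorcinol makes both bromines equivalent; the surviving one becomes the C5 acetyl group. The tertiary alcohol left by the epoxide is dehydrated to the isopropenyl group, and the (Z)-enoate is built on the C3 ester by Still–Gennari olefination.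

Key step: step 3

Remark: the target is read as the 2,3-cis isomer, (2S,3S), with the isopropenyl and acyloxy groups on the same face of the dihydrofuran ring; the descriptor at C2 changes along the route only because substituent priorities change, not the arrangement in space.

Step 1
Reactants: 1 3-methylbut-2-en-1-ol
Product: 2 (S)-(3,3-dimethyloxiran-2-yl)methanol
Conditions: Ti(OiPr)4 (5 mol%), L-(+)-diisopropyl tartrate (6 mol%), t-BuOOH, 4 Å MS, CH2Cl2, −20 °C
Reagents that add atoms: tert-butyl hydroperoxide CC(C)(C)OO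
Why: Katsuki–Sharpless asymmetric epoxidation of a 3,3-disubstituted allylic alcohol; the L-(+)-tartrate ligand should deliver oxygen to the face that gives the (S)-epoxy alcohol (same sense as geraniol to its (2S,3S)-epoxide), which sets the carbon that becomes C2.

Step 2
Reactants: 2 (S)-(3,3-dimethyloxiran-2-yl)methanol
Product: 3 (R)-3,3-dimethyloxirane-2-carbaldehyde
Conditions: (COCl)2, DMSO, CH2Cl2, −78 °C; Et3N, −78 → 0 °C; bulb-to-bulb distillation
Reagents that add atoms: none
Why: Swern oxidation at low temperature; the oxirane C–H is not readily enolized, so the stereocentre should be retained (the descriptor becomes R by priority change only).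

Step 3
Reactants: 4 4,6-dibromobenzene-1,3-diol; 3 (R)-3,3-dimethyloxirane-2-carbaldehyde
Product: 7 (2R,3S)-5-bromo-2-(2-hydroxypropan-2-yl)-2,3-dihydro-1-benzofuran-3,6-diol, via aryllithium trianion 5 (not isolated), via anti epoxy alcohol 6 (not isolated)
Conditions: 4, n-BuLi (2.0 equiv), THF, −78 °C; t-BuLi (2.0 equiv), −78 → −40 °C; then 3, −78 °C; then MeOH, −78 °C → rt
Reagents that add atoms: none
Why: Two equivalents of n-BuLi form the dilithium resorcinolate and t-BuLi exchanges one of its two equivalent bromines (a second exchange on the trianion is disfavoured), giving 2-lithiophenoxide 5, whose C–Li adds to the aldehyde of 3 to forge C3a–C3; once methanol has protonated the alkoxide, the ortho phenoxide opens the oxirane at its CH carbon to forge O1–C2. The closest known reaction types are the addition of lithium 2-lithiophenoxides to aldehydes and the base-induced cyclization of epoxidized ortho-prenylphenols to 2-(2-hydroxypropan-2-yl)dihydrobenzofurans, here telescoped in one flask. The dihydrofuran ring closes in the 5-exo-tet mode at the secondary oxirane carbon, which under basic conditions is preferred over 6-endo attack at the fully substituted carbon. C3 is set in the addition by Felkin–Anh control (the aryl group enters anti to the oxirane C–O bond and past the small α-hydrogen), giving anti epoxy alcohol 6; C2 stems from the Sharpless epoxidation and is inverted in the SN2 opening, so that anti 6 becomes the 2,3-cis ring. The step needs Felkin rather than chelation control (THF as donor solvent works against a lithium chelate) and attack by the phenoxide rather than by the C3 alkoxide (Payne rearrangement), which the methanol quench before warming secures; the distal phenoxide cannot reach the oxirane.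

Step 4
Reactants: 7 (2R,3S)-5-bromo-2-(2-hydroxypropan-2-yl)-2,3-dihydro-1-benzofuran-3,6-diol
Product: 8 (2R,3S)-5-bromo-6-[(tert-butyldimethylsilyl)oxy]-2-(2-hydroxypropan-2-yl)-2,3-dihydro-1-benzofuran-3-ol
Conditions: TBSCl (1.05 equiv), imidazole, DMF, 0 °C
Reagents that add atoms: tert-butyldimethylsilyl chloride CC(C)(C)[Si](C)(C)Cl
Why: Imidazole-mediated silylation should take the acidic, unhindered phenol in preference to the hindered secondary and the tertiary alcohol.

Step 5
Reactants: 8 (2R,3S)-5-bromo-6-[(tert-butyldimethylsilyl)oxy]-2-(2-hydroxypropan-2-yl)-2,3-dihydro-1-benzofuran-3-ol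
Product: 10 1-[(2R,3S)-6-[(tert-butyldimethylsilyl)oxy]-3-hydroxy-2-(2-hydroxypropan-2-yl)-2,3-dihydro-1-benzofuran-5-yl]ethan-1-one, via enol ether 9 (not isolated)
Conditions: tributyl(1-ethoxyvinyl)stannane, Pd(PPh3)4 (5 mol%), toluene, 100 °C; then 1 M aq. HCl, THF, 0 °C
Reagents that add atoms: tributyl(1-ethoxyvinyl)stannane CCCC[Sn](CCCC)(CCCC)C(=C)OCC; water O
Why: Stille coupling with an acetyl-anion equivalent tolerates the free alcohols, and the aryl enol ether should hydrolyse in cold dilute acid much faster than the benzylic alcohol ionizes or the aryl silyl ether cleaves.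

Step 6
Reactants: 11 ethyl 2-[bis(2,2,2-trifluoroethoxy)phosphoryl]propanoate
Product: 12 2-[bis(2,2,2-trifluoroethoxy)phosphoryl]propanoic acid
Conditions: LiOH·H2O (1.05 equiv), THF/H2O, 0 °C; then 1 M HCl to pH 2
Reagents that add atoms: lithium hydroxide [Li+].[OH-]
Why: Saponification with one equivalent of hydroxide at 0 °C should cleave the activated carboxylic ester before the phosphonate esters are touched.

Step 7
Reactants: 10 1-[(2R,3S)-6-[(tert-butyldimethylsilyl)oxy]-3-hydroxy-2-(2-hydroxypropan-2-yl)-2,3-dihydro-1-benzofuran-5-yl]ethan-1-one; 12 2-[bis(2,2,2-trifluoroethoxy)phosphoryl]propanoic acid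
Product: 13 (2R,3S)-5-acetyl-6-[(tert-butyldimethylsilyl)oxy]-2-(2-hydroxypropan-2-yl)-2,3-dihydro-1-benzofuran-3-yl 2-[bis(2,2,2-trifluoroethoxy)phosphoryl]propanoate
Conditions: DCC, DMAP (cat.), CH2Cl2, 0 °C → rt
Reagents that add atoms: none
Why: Steglich esterification acylates the secondary alcohol at oxygen (C3 configuration untouched) while the tertiary alcohol is too hindered; the two epimers at the phosphonate carbon converge in step 10.

Step 8
Reactants: 13 (2R,3S)-5-acetyl-6-[(tert-butyldimethylsilyl)oxy]-2-(2-hydroxypropan-2-yl)-2,3-dihydro-1-benzofuran-3-yl 2-[bis(2,2,2-trifluoroethoxy)phosphoryl]propanoate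
Product: 14 (2S,3S)-5-acetyl-6-[(tert-butyldimethylsilyl)oxy]-2-(prop-1-en-2-yl)-2,3-dihydro-1-benzofuran-3-yl 2-[bis(2,2,2-trifluoroethoxy)phosphoryl]propanoate
Conditions: SOCl2, pyridine, CH2Cl2, −20 → 0 °C
Reagents that add atoms: none
Why: Dehydration through the tertiary chlorosulfite with pyridine as base (E2) should take one of the six accessible methyl hydrogens rather than the single hindered C2–H, the classical conversion of hydroxyisopropyl into isopropenyl dihydrobenzofurans.

Step 9
Reactants: 15 (2Z)-but-2-ene-1,4-diyl diacetate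
Product: 16 2-oxoethyl acetate
Conditions: O3, CH2Cl2, −78 °C; then Me2S, −78 °C → rt; distillation
Reagents that add atoms: ozone O=[O+][O-]
Why: Ozonolysis with reductive work-up of the symmetrical alkene gives two molecules of the aldehyde.

Step 10
Reactants: 14 (2S,3S)-5-acetyl-6-[(tert-butyldimethylsilyl)oxy]-2-(prop-1-en-2-yl)-2,3-dihydro-1-benzofuran-3-yl 2-[bis(2,2,2-trifluoroethoxy)phosphoryl]propanoate; 16 2-oxoethyl acetate
Product: 17 (2S,3S)-5-acetyl-6-[(tert-butyldimethylsilyl)oxy]-2-(prop-1-en-2-yl)-2,3-dihydro-1-benzofuran-3-yl (2Z)-4-(acetyloxy)-2-methylbut-2-enoate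
Conditions: KN(SiMe3)2 (1.0 equiv), 18-crown-6, THF, −78 °C; then 16, −78 °C
Reagents that add atoms: none
Why: Still–Gennari variant of the Horner–Wadsworth–Emmons reaction: the trifluoroethyl phosphonate with a dissociated potassium counter-ion should give the kinetic (Z)-trisubstituted enoate (ester cis to CH2OAc), and one equivalent of base deprotonates only the phosphonate C–H, which is more acidic than the methyl ketone.

Step 11
Reactants: 17 (2S,3S)-5-acetyl-6-[(tert-butyldimethylsilyl)oxy]-2-(prop-1-en-2-yl)-2,3-dihydro-1-benzofuran-3-yl (2Z)-4-(acetyloxy)-2-methylbut-2-enoate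
Product: 18 (2S,3S)-5-acetyl-6-hydroxy-2-(prop-1-en-2-yl)-2,3-dihydro-1-benzofuran-3-yl (2Z)-4-(acetyloxy)-2-methylbut-2-enoate
Conditions: HF·pyridine, pyridine, THF, 0 °C
Reagents that add atoms: none
Why: Buffered fluoride cleavage of the aryl silyl ether avoids a free phenoxide (which could expel the para-benzylic carboxylate) and should leave both esters, the allylic acetate and the (Z)-alkene intact.

**Compound list**

1 | 3-methylbut-2-en-1-ol | CC(C)=CCO | starting material
2 | (S)-(3,3-dimethyloxiran-2-yl)methanol | OC[C@@H]1OC1(C)C | intermediate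
3 | (R)-3,3-dimethyloxirane-2-carbaldehyde | O=C[C@@H]1OC1(C)C | intermediate
4 | 4,6-dibromobenzene-1,3-diol | Oc1cc(O)c(Br)cc1Br | starting material
5 | dilithium 4-bromo-6-lithiobenzene-1,3-diolate | [Li]Oc1cc(O[Li])c(Br)cc1[Li] | intermediate
6 | (S)-(5-bromo-2,4-dihydroxyphenyl)[(2S)-3,3-dimethyloxiran-2-yl]methanol (present as its lithium phenoxide) | Oc1cc(O)c(Br)cc1[C@H](O)[C@@H]1OC1(C)C | intermediate
7 | (2R,3S)-5-bromo-2-(2-hydroxypropan-2-yl)-2,3-dihydro-1-benzofuran-3,6-diol | CC(C)(O)[C@@H]1Oc2cc(O)c(Br)cc2[C@@H]1O | intermediate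
8 | (2R,3S)-5-bromo-6-[(tert-butyldimethylsilyl)oxy]-2-(2-hydroxypropan-2-yl)-2,3-dihydro-1-benzofuran-3-ol | CC(C)(O)[C@@H]1Oc2cc(O[Si](C)(C)C(C)(C)C)c(Br)cc2[C@@H]1O | intermediate
9 | (2R,3S)-6-[(tert-butyldimethylsilyl)oxy]-5-(1-ethoxyethenyl)-2-(2-hydroxypropan-2-yl)-2,3-dihydro-1-benzofuran-3-ol | CC(C)(O)[C@@H]1Oc2cc(O[Si](C)(C)C(C)(C)C)c(C(=C)OCC)cc2[C@@H]1O | intermediate
10 | 1-[(2R,3S)-6-[(tert-butyldimethylsilyl)oxy]-3-hydroxy-2-(2-hydroxypropan-2-yl)-2,3-dihydro-1-benzofuran-5-yl]ethan-1-one | CC(C)(O)[C@@H]1Oc2cc(O[Si](C)(C)C(C)(C)C)c(C(C)=O)cc2[C@@H]1O | intermediate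
11 | ethyl 2-[bis(2,2,2-trifluoroethoxy)phosphoryl]propanoate (racemic) | CCOC(=O)C(C)P(=O)(OCC(F)(F)F)OCC(F)(F)F | starting material
12 | 2-[bis(2,2,2-trifluoroethoxy)phosphoryl]propanoic acid (racemic) | OC(=O)C(C)P(=O)(OCC(F)(F)F)OCC(F)(F)F | intermediate
13 | (2R,3S)-5-acetyl-6-[(tert-butyldimethylsilyl)oxy]-2-(2-hydroxypropan-2-yl)-2,3-dihydro-1-benzofuran-3-yl 2-[bis(2,2,2-trifluoroethoxy)phosphoryl]propanoate (both epimers at the phosphonate carbon) | CC(C)(O)[C@@H]1Oc2cc(O[Si](C)(C)C(C)(C)C)c(C(C)=O)cc2[C@@H]1OC(=O)C(C)P(=O)(OCC(F)(F)F)OCC(F)(F)F | intermediate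
14 | (2S,3S)-5-acetyl-6-[(tert-butyldimethylsilyl)oxy]-2-(prop-1-en-2-yl)-2,3-dihydro-1-benzofuran-3-yl 2-[bis(2,2,2-trifluoroethoxy)phosphoryl]propanoate (both epimers at the phosphonate carbon) | C=C(C)[C@@H]1Oc2cc(O[Si](C)(C)C(C)(C)C)c(C(C)=O)cc2[C@@H]1OC(=O)C(C)P(=O)(OCC(F)(F)F)OCC(F)(F)F | intermediate
15 | (2Z)-but-2-ene-1,4-diyl diacetate | CC(=O)OC/C=C\COC(C)=O | starting material
16 | 2-oxoethyl acetate | CC(=O)OCC=O | intermediate
17 | (2S,3S)-5-acetyl-6-[(tert-butyldimethylsilyl)oxy]-2-(prop-1-en-2-yl)-2,3-dihydro-1-benzofuran-3-yl (2Z)-4-(acetyloxy)-2-methylbut-2-enoate | C=C(C)[C@@H]1Oc2cc(O[Si](C)(C)C(C)(C)C)c(C(C)=O)cc2[C@@H]1OC(=O)/C(C)=C\COC(C)=O | intermediate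
18 | (2S,3S)-5-acetyl-6-hydroxy-2-(prop-1-en-2-yl)-2,3-dihydro-1-benzofuran-3-yl (2Z)-4-(acetyloxy)-2-methylbut-2-enoate | C=C(C)[C@@H]1Oc2cc(O)c(C(C)=O)cc2[C@@H]1OC(=O)/C(C)=C\COC(C)=O | target

**Step count.** Total: 11 steps. Longest linear sequence: 9 steps (1, 2, 3, 4, 5, 7, 8, 10, 11).

**Steps most likely to fail**

Step 3. The facial selectivity of the aryllithium addition may be poor if a lithium chelate between the aldehyde and oxirane oxygens competes with the Felkin–Anh mode; the C3 epimer would then form and close to the trans ring. The fallback sets C3 by reduction instead of addition. It sets out from 8, carried as a mixture with its C3 epimer. Oxidation with Dess–Martin periodinane (NaHCO3, CH2Cl2) would give the ketone (2S)-5-bromo-6-[(tert-butyldimethylsilyl)oxy]-2-(2-hydroxypropan-2-yl)-1-benzofuran-3(2H)-one F1. Reduction with LiBH(s-Bu)3 in THF at −78 °C should deliver hydride to the face opposite the C2 substituent and so come back to the cis alcohol 8.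

Step 8. Activation of the tertiary alcohol next to the C3 ester may go astray: elimination into the ring (C2–H) followed by loss of the carboxylate and aromatization, or capture of the developing cation by the neighbouring ester carbonyl with acyl transfer. The fallback dehydrates before the ester is in place and sets out from 10. Silylation of the secondary alcohol (Et3SiCl, imidazole, DMF) would give 1-[(2R,3S)-6-[(tert-butyldimethylsilyl)oxy]-2-(2-hydroxypropan-2-yl)-3-[(triethylsilyl)oxy]-2,3-dihydro-1-benzofuran-5-yl]ethan-1-one F2. Syn-elimination with the Burgess reagent (toluene, 50 °C) would give 1-[(2S,3S)-6-[(tert-butyldimethylsilyl)oxy]-2-(prop-1-en-2-yl)-3-[(triethylsilyl)oxy]-2,3-dihydro-1-benzofuran-5-yl]ethan-1-one F3. Selective removal of the alkyl silyl ether (AcOH/THF/H2O) would give 1-[(2S,3S)-6-[(tert-butyldimethylsilyl)oxy]-3-hydroxy-2-(prop-1-en-2-yl)-2,3-dihydro-1-benzofuran-5-yl]ethan-1-one F4, and esterification with 12 (DCC, DMAP) comes back to 14.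

Step 10. Z selectivity may erode, or the base may act elsewhere on the substrate (enolization of the methyl ketone, elimination of the C3 carboxylate). The fallback makes the alkene on a small fragment and attaches it afterwards; it sets out from 12 and 10.
- Steglich esterification of 12 with tert-butanol (DCC, DMAP) would give tert-butyl 2-[bis(2,2,2-trifluoroethoxy)phosphoryl]propanoate F5.
- Still–Gennari olefination with 16 (KN(SiMe3)2, 18-crown-6, THF, −78 °C) would give tert-butyl (2Z)-4-(acetyloxy)-2-methylbut-2-enoate F6.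
- Trifluoroacetic acid in CH2Cl2 would release (2Z)-4-(acetyloxy)-2-methylbut-2-enoic acid F7.
- Yamaguchi esterification of 10 with F7 (2,4,6-trichlorobenzoyl chloride, Et3N, then DMAP, toluene) would give (2R,3S)-5-acetyl-6-[(tert-butyldimethylsilyl)oxy]-2-(2-hydroxypropan-2-yl)-2,3-dihydro-1-benzofuran-3-yl (2Z)-4-(acetyloxy)-2-methylbut-2-enoate F8.
- Dehydration of F8 as in step 8 (SOCl2, pyridine) comes back to 17.

**Further compounds**

F1 | step 3 | (2S)-5-bromo-6-[(tert-butyldimethylsilyl)oxy]-2-(2-hydroxypropan-2-yl)-1-benzofuran-3(2H)-one | CC(C)(O)[C@@H]1Oc2cc(O[Si](C)(C)C(C)(C)C)c(Br)cc2C1=O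
F2 | step 8 | 1-[(2R,3S)-6-[(tert-butyldimethylsilyl)oxy]-2-(2-hydroxypropan-2-yl)-3-[(triethylsilyl)oxy]-2,3-dihydro-1-benzofuran-5-yl]ethan-1-one | CC(C)(O)[C@@H]1Oc2cc(O[Si](C)(C)C(C)(C)C)c(C(C)=O)cc2[C@@H]1O[Si](CC)(CC)CC
F3 | step 8 | 1-[(2S,3S)-6-[(tert-butyldimethylsilyl)oxy]-2-(prop-1-en-2-yl)-3-[(triethylsilyl)oxy]-2,3-dihydro-1-benzofuran-5-yl]ethan-1-one | C=C(C)[C@@H]1Oc2cc(O[Si](C)(C)C(C)(C)C)c(C(C)=O)cc2[C@@H]1O[Si](CC)(CC)CC
F4 | step 8 | 1-[(2S,3S)-6-[(tert-butyldimethylsilyl)oxy]-3-hydroxy-2-(prop-1-en-2-yl)-2,3-dihydro-1-benzofuran-5-yl]ethan-1-one | C=C(C)[C@@H]1Oc2cc(O[Si](C)(C)C(C)(C)C)c(C(C)=O)cc2[C@@H]1O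
F5 | step 10 | tert-butyl 2-[bis(2,2,2-trifluoroethoxy)phosphoryl]propanoate | CC(C(=O)OC(C)(C)C)P(=O)(OCC(F)(F)F)OCC(F)(F)F
F6 | step 10 | tert-butyl (2Z)-4-(acetyloxy)-2-methylbut-2-enoate | CC(C)(C)OC(=O)/C(C)=C\COC(C)=O
F7 | step 10 | (2Z)-4-(acetyloxy)-2-methylbut-2-enoic acid | OC(=O)/C(C)=C\COC(C)=O
F8 | step 10 | (2R,3S)-5-acetyl-6-[(tert-butyldimethylsilyl)oxy]-2-(2-hydroxypropan-2-yl)-2,3-dihydro-1-benzofuran-3-yl (2Z)-4-(acetyloxy)-2-methylbut-2-enoate | CC(C)(O)[C@@H]1Oc2cc(O[Si](C)(C)C(C)(C)C)c(C(C)=O)cc2[C@@H]1OC(=O)/C(C)=C\COC(C)=O
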